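**Retrosynthetic overview**
1. Target ⇐ Δ8 acrylate methyl ester that already carries the 6α-angelate: α-epoxidation and 5-exo lactonisation form the lactone ring last and set C-8 and C-9.
2. C-7 side chain ⇐ Johnson–Claisen transfer from the 9β-allylic alcohol of a ring B enone, then α-methylenation.
3. Key disconnection: trans-fused 7-oxanorbornane/cyclohexenone ⇐ α-chloro 8-oxabicyclo[3.2.1]octan-3-one with a (Z)-iodovinyl carbinol arm; an internal vinyllithium adds to the ketone and the alkoxide undergoes a quasi-Favorskii 1,2-shift (seven-membered ring contracts to ring A, cyclopentenol expands to ring B).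
4. That precursor ⇐ syn-aldol with (Z)-3-iodoacrolein, exo C-methylation of an α-chloro ketone, hydrogenation, [4+3] cycloaddition of 2-methylfuran with the chloro-oxyallyl cation from 1,3-dichloroacetone.
5. Ring order: oxygen-bridged seven-membered ring → rings A and B together in the ring-contraction step → lactone.

Assumption: compounds 19 to 29 are named with eudesmane numbering (C-1 to C-15; all have 5α-H, 10β-CH3, 4α-CH3); compounds 4 to 6 are racemic and drawn as the enantiomer carried on after the resolution in step 3; the target is read as (1R,4S,5S,6S,7S,8S,9S,10S)-6α-angeloyloxy-1β,4β-epoxy-9α-hydroxyeudesm-11(13)-en-12,8β-olide.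

**Step 1**
Reactants: 1 2-methylfuran; 2 1,3-dichloropropan-2-one
Product: 4 rac-(1R,4S,5R)-4-chloro-1-methyl-8-oxabicyclo[3.2.1]oct-6-en-3-one, via chloro-oxyallyl cation 3 (not isolated)
Conditions: Et3N, CF3CH2OH, 0 °C → rt
Reagents that add atoms: none
Why: Base-mediated (Föhlisch-type) [4+3] cycloaddition: enolisation of 2 and loss of chloride give cation 3, whose more cationic, chlorine-bearing terminus bonds preferentially to the unsubstituted α-carbon of the furan, so chlorine sits next to the CH bridgehead (minor regioisomer removed by chromatography); both bridgehead centres are set here as a racemate, and the chloride centre is planarised again in step 3.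

**Step 2**
Reactants: 4 rac-(1R,4S,5R)-4-chloro-1-methyl-8-oxabicyclo[3.2.1]oct-6-en-3-one
Product: 5 rac-(1S,4S,5R)-4-chloro-1-methyl-8-oxabicyclo[3.2.1]octan-3-one
Conditions: H2 (1 atm), Rh/Al2O3 (5 wt % Rh), EtOAc, rt
Reagents that add atoms: none
Why: Catalytic hydrogenation of the strained cis-alkene is much faster than C–Cl hydrogenolysis or ketone reduction on rhodium; no stereocentre is formed, and the saturated bridge screens the endo face in the two enolate reactions that follow.

**Step 3**
Reactants: 5 rac-(1S,4S,5R)-4-chloro-1-methyl-8-oxabicyclo[3.2.1]octan-3-one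
Product: 7 (1S,4S,5R)-4-chloro-1,4-dimethyl-8-oxabicyclo[3.2.1]octan-3-one, via potassium enolate 6 (not isolated)
Conditions: KN(SiMe3)2, THF, −78 °C; MeI, −78 → −30 °C; then preparative SFC on an amylose tris(3,5-dimethylphenylcarbamate) phase (CO2/MeOH)
Reagents that add atoms: iodomethane, CI
Why: Enolate C-alkylation: the α-chloro C–H is the most acidic and least hindered α-position, and MeI attacks enolate 6 on the exo face (syn to the oxygen bridge, axial entry), which leaves chlorine equatorial and antiperiplanar to the C-2–C-3 ring bond as the later 1,2-shift requires; the chiral-phase resolution fixes the absolute configuration at the bridgeheads.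

**Step 4**
Reactants: 7 (1S,4S,5R)-4-chloro-1,4-dimethyl-8-oxabicyclo[3.2.1]octan-3-one; 8 ethyl (2Z)-3-iodoprop-2-enoate
Product: 12 (1S,2S,4S,5R)-4-chloro-2-[(1R,2Z)-1-hydroxy-3-iodoprop-2-en-1-yl]-1,4-dimethyl-8-oxabicyclo[3.2.1]octan-3-one, via (2Z)-3-iodoprop-2-enal 9 (not isolated), via lithium enolate 10 (not isolated), via triisopropoxytitanium enolate 11 (not isolated)
Conditions: 8, i-Bu2AlH, CH2Cl2, −78 °C (cold solution of 9 used at once); 7, LiN(i-Pr)2, THF, −78 °C; ClTi(OiPr)3, −78 → −40 °C; 9, −78 °C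
Reagents that add atoms: none
Why: Half-reduction of the ester gives aldehyde 9, and the triisopropoxytitanium enolate 11 undergoes a syn-selective (erythro) titanium aldol addition on its exo face, which sets C-2 (side chain axial) and the carbinol centre, the future C-5 and C-6; the equatorial C–Cl bond lies in the enolate plane and cannot close to a Favorskii cyclopropanone.

**Step 5**
Reactants: 12 (1S,2S,4S,5R)-4-chloro-2-[(1R,2Z)-1-hydroxy-3-iodoprop-2-en-1-yl]-1,4-dimethyl-8-oxabicyclo[3.2.1]octan-3-one; 13 angelic acid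
Product: 19 6α-angeloyloxy-1β,4β-epoxy-11,12,13-trinoreudesm-7-en-9-one, via mixed anhydride 14 (not isolated), via lithium alkoxide 15 (not isolated), via vinyllithium alkoxide 16 (not isolated), via tricyclic dialkoxide 17 (not isolated), via enone alkoxide 18 (not isolated)
Conditions: 13, 2,4,6-Cl3C6H2COCl, Et3N, toluene, rt, filtered (solution of 14); 12, LiN(SiMe3)2, Et2O–THF, −78 °C; t-BuLi (2.1 equiv), −100 °C; −100 → 20 °C; then 14, −78 → 0 °C
Reagents that add atoms: none
Why: Proposed new method: iodine–lithium exchange gives (Z)-vinyllithium 16, which adds 5-exo to the flanking ketone from the exo face to give the cis-fused alkoxide 17; in its chair-like form the ring bond C-2–C-3 is antiperiplanar to the equatorial C–Cl bond (the vinyl group and the oxygen are gauche, so vinyl shift and epoxide closure lack alignment), so the alkoxide drives a quasi-Favorskii (semibenzilic) 1,2-shift of C-2 from the carbinol carbon to C-4 with inversion at C-4 and retention at C-2; this contracts the seven-membered ring to the 7-oxanorbornane, expands the cyclopentenol to the ring B cyclohexenone, fixes quaternary C-10 (methyl exo, acyl endo) and pays for the strained trans ring fusion in an irreversible step; the closest known reaction types are the hydride- or alkyllithium-triggered quasi-Favorskii ring contraction of α-halo [4+3] cycloadducts and the anionic cyclisation of vinyl iodides onto ketones; alkoxide 18 is acylated in the same flask by 14 at its unhindered angeloyl carbonyl.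

**Step 6**
Reactants: 19 6α-angeloyloxy-1β,4β-epoxy-11,12,13-trinoreudesm-7-en-9-one
Product: 20 6α-angeloyloxy-1β,4β-epoxy-11,12,13-trinoreudesm-7-en-9β-ol
Conditions: NaBH4, CeCl3·7H2O, MeOH, −78 → −40 °C
Reagents that add atoms: none
Why: Luche 1,2-reduction; hydride adds to C-9 from the α face, anti to the axial 10β-methyl group, giving the 9β-allylic alcohol without touching the angelate or the alkene.

**Step 7**
Reactants: 20 6α-angeloyloxy-1β,4β-epoxy-11,12,13-trinoreudesm-7-en-9β-ol; 21 trimethyl orthoacetate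
Product: 23 methyl 6α-angeloyloxy-1β,4β-epoxy-13-noreudesm-8-en-12-oate, via mixed ketene acetal 22 (not isolated)
Conditions: 21 (10 equiv), EtCO2H (cat.), xylene, 135 °C, MeOH distilled off
Reagents that add atoms: none
Why: Johnson–Claisen orthoester rearrangement; ketene acetal 22 transfers the two-carbon unit suprafacially from the 9β-oxygen to the β face of C-7, which sets C-7 (7α-H) and moves the alkene to C-8/C-9.

**Step 8**
Reactants: 23 methyl 6α-angeloyloxy-1β,4β-epoxy-13-noreudesm-8-en-12-oate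
Product: 27 methyl 6α-angeloyloxy-1β,4β-epoxyeudesma-8,11(13)-dien-12-oate, via lithium ester enolate 24 (not isolated), via Mannich base 25 (not isolated), via trimethylammonium iodide 26 (not isolated)
Conditions: LiN(i-Pr)2 (1.05 equiv), THF, −78 °C; CH2=NMe2+ I−, −78 → −20 °C; MeI, MeOH, rt; NaHCO3, CH2Cl2–H2O, rt
Reagents that add atoms: dimethylmethyleneiminium iodide (Eschenmoser's salt), C=[N+](C)C.[I-]
Why: Eschenmoser α-methylenation (ester-enolate Mannich reaction, N-methylation, mild E1cB elimination); the saturated ester α-CH2 is deprotonated kinetically much faster than the γ-CH3 of the hindered angelate, which has no α-hydrogen, and no stereocentre is touched.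

**Step 9**
Reactants: 27 methyl 6α-angeloyloxy-1β,4β-epoxyeudesma-8,11(13)-dien-12-oate
Product: 29 6α-angeloyloxy-1β,4β-epoxy-9α-hydroxyeudesm-11(13)-en-12,8β-olide, via epoxy ester 28 (not isolated)
Conditions: m-CPBA, NaHCO3, CH2Cl2, 0 °C; then camphorsulfonic acid (10 mol %), wet CH2Cl2, 0 °C → rt
Reagents that add atoms: 3-chloroperoxybenzoic acid, OOC(=O)c1cccc(Cl)c1; water, O
Why: Prilezhaev epoxidation of the only electron-rich alkene from the α face (anti to the 10β-methyl group and the 7β side chain), then acid-catalysed 5-exo epoxy-ester lactonisation with inversion at C-8; this gives the cis-fused 8β,12-lactone and leaves the epoxide oxygen as the 9α-hydroxyl, setting C-8 and C-9.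

**Compound list**
1 | 2-methylfuran | Cc1ccco1 | starting material
2 | 1,3-dichloropropan-2-one | O=C(CCl)CCl | starting material
3 | 1-chloro-2-oxidoallyl cation (chloro-oxyallyl cation, not isolated) | [CH2+]C([O-])=CCl | intermediate
4 | rac-(1R,4S,5R)-4-chloro-1-methyl-8-oxabicyclo[3.2.1]oct-6-en-3-one (Cl equatorial) | O=C1C[C@]2(C)C=C[C@@H](O2)[C@@H]1Cl | intermediate
5 | rac-(1S,4S,5R)-4-chloro-1-methyl-8-oxabicyclo[3.2.1]octan-3-one | O=C1C[C@]2(C)CC[C@@H](O2)[C@@H]1Cl | intermediate
6 | potassium enolate of 5 (C-3/C-4 chloro-enolate, racemic, not isolated) | [K+].[O-]C1=C(Cl)[C@H]2CC[C@@](C)(C1)O2 | intermediate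
7 | (1S,4S,5R)-4-chloro-1,4-dimethyl-8-oxabicyclo[3.2.1]octan-3-one (4-CH3 axial and syn to the O bridge, Cl equatorial) | O=C1C[C@]2(C)CC[C@@H](O2)[C@]1(C)Cl | intermediate
8 | ethyl (2Z)-3-iodoprop-2-enoate | CCOC(=O)/C=C\I | starting material
9 | (2Z)-3-iodoprop-2-enal (not isolated) | O=C/C=C\I | intermediate
10 | lithium enolate of 7 (C-2/C-3, not isolated) | [Li]OC1=C[C@]2(C)CC[C@@H](O2)[C@]1(C)Cl | intermediate
11 | triisopropoxytitanium enolate of 7 (not isolated) | CC(C)O[Ti](OC(C)C)(OC(C)C)OC1=C[C@]2(C)CC[C@@H](O2)[C@]1(C)Cl | intermediate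
12 | (1S,2S,4S,5R)-4-chloro-2-[(1R,2Z)-1-hydroxy-3-iodoprop-2-en-1-yl]-1,4-dimethyl-8-oxabicyclo[3.2.1]octan-3-one (side chain axial, syn to the O bridge) | O=C1[C@@H]([C@@H](O)/C=C\I)[C@]2(C)CC[C@@H](O2)[C@]1(C)Cl | intermediate
13 | angelic acid, (2Z)-2-methylbut-2-enoic acid | C/C=C(/C)C(=O)O | starting material
14 | angelic 2,4,6-trichlorobenzoic anhydride (not isolated) | C/C=C(/C)C(=O)OC(=O)c1c(Cl)cc(Cl)cc1Cl | intermediate
15 | lithium alkoxide of 12 (not isolated) | O=C1[C@@H]([C@@H](O[Li])/C=C\I)[C@]2(C)CC[C@@H](O2)[C@]1(C)Cl | intermediate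
16 | (Z)-vinyllithium lithium alkoxide from 15 (not isolated) | O=C1[C@@H]([C@@H](O[Li])/C=C\[Li])[C@]2(C)CC[C@@H](O2)[C@]1(C)Cl | intermediate
17 | dilithium dialkoxide of the cis-fused cyclopentenol-annulated 8-oxabicyclo[3.2.1]octane (tertiary C–O axial, Cl equatorial, not isolated) | [Li]O[C@]12C=C[C@H](O[Li])[C@H]1[C@]1(C)CC[C@@H](O1)[C@]2(C)Cl | intermediate
18 | lithium 1β,4β-epoxy-9-oxo-11,12,13-trinoreudesm-7-en-6α-olate (not isolated) | O=C1C=C[C@H](O[Li])[C@@H]2[C@]1(C)[C@H]1CC[C@]2(C)O1 | intermediate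
19 | 6α-angeloyloxy-1β,4β-epoxy-11,12,13-trinoreudesm-7-en-9-one | O=C1C=C[C@H](OC(=O)/C(C)=C\C)[C@@H]2[C@]1(C)[C@H]1CC[C@]2(C)O1 | intermediate
20 | 6α-angeloyloxy-1β,4β-epoxy-11,12,13-trinoreudesm-7-en-9β-ol | O[C@H]1C=C[C@H](OC(=O)/C(C)=C\C)[C@@H]2[C@]1(C)[C@H]1CC[C@]2(C)O1 | intermediate
21 | trimethyl orthoacetate (1,1,1-trimethoxyethane) | CC(OC)(OC)OC | starting material
22 | 9β-O-(1-methoxyvinyl) ketene acetal of 20 (not isolated) | C=C(OC)O[C@H]1C=C[C@H](OC(=O)/C(C)=C\C)[C@@H]2[C@]1(C)[C@H]1CC[C@]2(C)O1 | intermediate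
23 | methyl 6α-angeloyloxy-1β,4β-epoxy-13-noreudesm-8-en-12-oate (7α-H) | COC(=O)C[C@@H]1C=C[C@@]2(C)[C@H]3CC[C@](C)(O3)[C@@H]2[C@H]1OC(=O)/C(C)=C\C | intermediate
24 | lithium enolate of 23 (not isolated) | COC(O[Li])=C[C@@H]1C=C[C@@]2(C)[C@H]3CC[C@](C)(O3)[C@@H]2[C@H]1OC(=O)/C(C)=C\C | intermediate
25 | methyl 6α-angeloyloxy-13-(dimethylamino)-1β,4β-epoxyeudesm-8-en-12-oate (both C-11 epimers, not isolated) | COC(=O)C(CN(C)C)[C@@H]1C=C[C@@]2(C)[C@H]3CC[C@](C)(O3)[C@@H]2[C@H]1OC(=O)/C(C)=C\C | intermediate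
26 | 13-trimethylammonium iodide of 25 (not isolated) | [I-].COC(=O)C(C[N+](C)(C)C)[C@@H]1C=C[C@@]2(C)[C@H]3CC[C@](C)(O3)[C@@H]2[C@H]1OC(=O)/C(C)=C\C | intermediate
27 | methyl 6α-angeloyloxy-1β,4β-epoxyeudesma-8,11(13)-dien-12-oate | COC(=O)C(=C)[C@@H]1C=C[C@@]2(C)[C@H]3CC[C@](C)(O3)[C@@H]2[C@H]1OC(=O)/C(C)=C\C | intermediate
28 | methyl 6α-angeloyloxy-1β,4β:8α,9α-diepoxyeudesm-11(13)-en-12-oate (not isolated) | COC(=O)C(=C)[C@@H]1[C@H]2O[C@H]2[C@@]3(C)[C@H]4CC[C@](C)(O4)[C@@H]3[C@H]1OC(=O)/C(C)=C\C | intermediate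
29 | CNP0328162.1, (1R,4S,5S,6S,7S,8S,9S,10S)-6α-angeloyloxy-1β,4β-epoxy-9α-hydroxyeudesm-11(13)-en-12,8β-olide | C=C1C(=O)O[C@H]2[C@@H]1[C@H](OC(=O)/C(C)=C\C)[C@@H]1[C@@](C)([C@@H]2O)[C@H]2CC[C@]1(C)O2 | target

**Totals**
Total step count: 9.
Longest linear sequence: 9 steps (1 and 2 to 29); 8, 13 and 21 are bought and enter in steps 4, 5 and 7.

**The three steps most likely to fail**

Step 5 (the proposed new cascade). It may stall at the tricyclic alkoxide, or the vinyl group may migrate if the six-membered ring flips to a boat. Fallback with known chemistry, setting out from 7: the titanium aldol of step 4 run with acrolein gives the vinyl carbinol (1S,2S,4S,5R)-4-chloro-2-[(1S)-1-hydroxyprop-2-en-1-yl]-1,4-dimethyl-8-oxabicyclo[3.2.1]octan-3-one F3. Deprotonation with LiN(SiMe3)2 and addition of vinyllithium (THF, −78 °C → rt) triggers the established intermolecular organolithium quasi-Favorskii ring contraction; quenching the alkoxide with 14 gives the dienone 2-endo-acryloyl-3-exo-[(1S)-1-(angeloyloxy)prop-2-en-1-yl]-1,3-exo-dimethyl... more simply the 7-oxanorbornane dienone angelate F4. Ring-closing metathesis with the second-generation Grubbs catalyst (CH2Cl2, 40 °C) then closes ring B, and the route comes back at 19.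

Step 4 (syn- and exo-selective aldol at a hindered α-carbon with a labile aldehyde). The 4-methyl group is syn-axial to the incoming aldehyde, and erythro selectivity of the titanium enolate may be modest. Fallback, setting out from 7: the ordinary lithium enolate (LiN(i-Pr)2, THF, −78 °C; 9) gives the threo adduct through a closed chair transition state, the carbinol epimer (1S,2S,4S,5R)-4-chloro-2-[(1S,2Z)-1-hydroxy-3-iodoprop-2-en-1-yl]-1,4-dimethyl-8-oxabicyclo[3.2.1]octan-3-one F1. The step 5 cascade is run on F1 with an aqueous quench to give 1β,4β-epoxy-6β-hydroxy-11,12,13-trinoreudesm-7-en-9-one F2. Mitsunobu esterification with 13 (PPh3, DIAD, toluene, 0 °C → rt) then installs the angelate with inversion at C-6, and the route comes back at 19.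

Step 8 (strong base in the presence of the angelate; risk of γ-deprotonation or intramolecular Claisen acyl transfer). Fallback, setting out from 20: acylation with methyl malonyl chloride (pyridine, CH2Cl2, 0 °C) gives the mixed malonate 9β-O-(methoxycarbonylacetyl) derivative of 20 F5. Ireland–Claisen rearrangement of its silyl ketene acetal (Me3SiOTf, Et3N, toluene, rt → 60 °C, aqueous work-up) gives the malonic half-ester methyl hydrogen 2-(6α-angeloyloxy-1β,4β-epoxy-11,12,13-trinoreudesm-8-en-7β-yl)malonate F6. Decarboxylative Mannich methylenation (paraformaldehyde, Et2NH, EtOAc, 70 °C) needs no strong base, and the route comes back at 27.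

**Further compounds**
F1 | step 4 | (1S,2S,4S,5R)-4-chloro-2-[(1S,2Z)-1-hydroxy-3-iodoprop-2-en-1-yl]-1,4-dimethyl-8-oxabicyclo[3.2.1]octan-3-one | O=C1[C@@H]([C@H](O)/C=C\I)[C@]2(C)CC[C@@H](O2)[C@]1(C)Cl
F2 | step 4 | 1β,4β-epoxy-6β-hydroxy-11,12,13-trinoreudesm-7-en-9-one | O=C1C=C[C@@H](O)[C@@H]2[C@]1(C)[C@H]1CC[C@]2(C)O1
F3 | step 5 | (1S,2S,4S,5R)-4-chloro-2-[(1S)-1-hydroxyprop-2-en-1-yl]-1,4-dimethyl-8-oxabicyclo[3.2.1]octan-3-one | O=C1[C@@H]([C@@H](O)C=C)[C@]2(C)CC[C@@H](O2)[C@]1(C)Cl
F4 | step 5 | 7-oxanorbornane dienone angelate (2-endo-acryloyl, 2-exo-methyl, 3-exo-[1-(angeloyloxy)allyl], bridgehead methyl next to C-3) | C=CC(=O)[C@]1(C)[C@@H]([C@@H](OC(=O)/C(C)=C\C)C=C)[C@]2(C)CC[C@H]1O2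
F5 | step 8 | 6α-angeloyloxy-1β,4β-epoxy-11,12,13-trinoreudesm-7-en-9β-yl methyl malonate | COC(=O)CC(=O)O[C@H]1C=C[C@H](OC(=O)/C(C)=C\C)[C@@H]2[C@]1(C)[C@H]1CC[C@]2(C)O1
F6 | step 8 | methyl hydrogen 2-(6α-angeloyloxy-1β,4β-epoxy-11,12,13-trinoreudesm-8-en-7β-yl)malonate (C-11 epimers) | COC(=O)C(C(=O)O)[C@@H]1C=C[C@@]2(C)[C@H]3CC[C@](C)(O3)[C@@H]2[C@H]1OC(=O)/C(C)=C\C
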